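## Analysis of the target

The target 23 is built on a (7R,8S,7'R,8'S)-syringaresinol core, a cis-fused 3,7-dioxabicyclo[3.3.0]octane (ring carbons C7, C8, C9 and C7', C8', C9') whose C7 and C7' each carry an exo 3,5-dimethoxy-4-oxyphenyl (syringyl) ring. Three guaiacylglycerol chains, Ar–CαH(OH)–CβH(OAr')–CγH2OH, are attached through Cβ–O–aryl ether bonds: one on each syringyl O4 and a third on O4 of one of the two guaiacyl rings so introduced, which removes the C2 symmetry of the core from the molecule as a whole. Of the ten stereocentres, the four of the bicycle are locked to one another by the ring fusion, whereas the other six form three isolated Cα/Cβ pairs, all erythro: (αS,βR) in the two syringyl-bound units and (αR,βS) in the outer unit. These pairs are separated from the core and from each other by aromatic rings, so none can control another and each has to be set in the absolute sense. The three Cα carbinols and the ring carbons C7 and C7' are benzylic and para to an oxygen substituent; they ionise under acid (epimerisation through quinone-methide-like cations), are liable to hydrogenolysis and sit beside oxidisable phenols. The difficulty is threefold: six acyclic stereocentres with no ring to lean on, two chemically equivalent ends that must end up different, and a deprotection that spares five benzylic C–O bonds. The strategy rests on one structural fact: in every chain Cα, Cβ and Cγ correspond to the carboxyl carbon, C2 and C3 of serine, so Cβ can be taken from L- or D-serine and Cα created by adding the guaiacyl ring to the aldehyde made from the carboxyl carbon.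

## Retrosynthetic reasoning

The last operation should be a pure deprotection. In 22 all seven masked hydroxyls (three Cγ–O, two inner Cα–O and two phenols) are silyl ethers, so only O–Si bonds are cut on the way to 23. Silicon is used at every position because buffered fluoride needs neither acid nor hydrogen, both of which threaten the five benzylic C–O bonds. Benzyl ethers on the phenols are avoided for that reason.

22 is cut at the Cα–aryl bond of the outer unit, giving the α-aryloxy aldehyde 21 and the aryltitanium reagent 12. This bond is chosen because its formation creates Cα directly next to the already fixed Cβ, so the existing centre can direct the new one. Cutting Cα–Cβ instead would create both centres at once and demand an external controller. 12 is made from aryl bromide 10 through aryllithium 11, and 10 from phenol 9. The forward reaction must add the aryl group anti to the Cβ–OAr bond without epimerising the aldehyde.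

21 is traced through ester 20 to phenol 15 and hydroxy ester 19, cutting the aryl O–Cβ bond. The forward reaction is an SN2 etherification with inversion, so the (S)-Cβ of the outer unit requires the (R)-carbinol 19. 19 is available from D-serine 16 through 17 and 18 with C2 untouched. This cut places the serine carbons exactly on Cα (as the ester carbon), Cβ and Cγ.

15 differs from 14 by one free phenol. 14 is C2-symmetric, so its two aryl silyl ethers are equivalent and unmasking one of them is statistical. The statistical event is placed on a deprotection rather than on a coupling because material that is left untouched or is unmasked twice can be brought back to 14. 14 is 13 with its two Cα hydroxyls silylated; this is needed because free benzylic alcohols would themselves be activated in the later etherification.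

13 is cut at both inner Cα–aryl bonds at once, giving bis-aldehyde 8 and two molecules of 12. Because 8 has a C2 axis, its two formyl groups are the same functional group twice, and one operation builds two C–C bonds and two stereocentres. The forward reaction needs the same anti (polar Felkin–Anh) selectivity as above, now from (R)-Cβ, at both ends.

8 follows from diester 7 by partial reduction, and 7 is cut at both syringyl O–Cβ bonds into the racemic core 6 and two molecules of hydroxy ester 4. Inversion in the etherification means that (R)-Cβ requires (S)-4, which L-serine 1 provides through 2 and 3. Because 4 is enantiopure and 6 is racemic, the same step turns the two enantiomers of the core into diastereomers, of which only 7 is carried forward. The arms thus act as the resolving agent and no separate resolution is planned.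

6 is cut at C8–C8' and at the two C7–O ring bonds back to two molecules of sinapyl alcohol 5. Oxidative phenol coupling forms the whole bicycle with its relative configuration in one step, because the methoxy groups block both ortho positions and direct the coupling to C8. The price is that 6 is racemic, which the preceding disconnection deals with.

## Alternatives that were turned down

Alternative 1: The core is disconnected at C7–C8 and C7'–C8' (and later at both ring C–O bonds) into three pieces. These are butenolide A1, a (5S)-5-menthyloxy-2(5H)-furanone with a (1S,2R,5S)-menthyl group, as the C8–C8'–C9–C9' unit; the lithiated dithiane A2 as C7 with its aryl ring; and aldehyde A3 as C7'. In the forward key step A2 adds in conjugate fashion to A1 on the face away from the menthyloxy group, and the enolate so formed is trapped by A3, giving the trans-3,4-disubstituted lactone A4 in one flask.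
- For: C8 and C8' are set in the absolute sense by an auxiliary. The two aryl rings enter as different reagents (benzyl and allyl ethers), so the two phenols of the core are distinguished from the outset.
- Against: A4 is still far from a furofuran. It needs dithiane removal, ketone reduction with a new centre at C7, reduction of the lactone and acetal carbons, and two ring closures. The carbinol centre from the aldol step is uncontrolled and must be corrected in an acid-mediated cyclisation that can also give the C7-epimeric series. The auxiliary required is the less common antipode. None of the six arm stereocentres is addressed, so the serine and aryl-addition sequence would have to follow anyway.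
- Comparison: this alternative is stronger on two points: no separation of 7 from its core diastereomer and no statistical unmasking (14 to 15). The chosen strategy offers in exchange a one-step core from 5 and a key step placed where most of the stereochemical load of 23 lies. Overall it should be shorter by roughly the six to eight steps that converting A4 into a protected core would cost.

Alternative 2: One tetrahydrofuran ring is cut at C7–C8 and C9'–C8', leading to the enantiopure 5-aryl butenolide A5 (carrying C7', C8', C8 and C9) and the aryl (trimethylsilyl)methyl acetal A6 (C7, its oxygen and C9'). Forward, Lewis-acid ionisation of A6 and fluoride-induced loss of the silyl group unmask the carbonyl ylide A7. It adds as a 1,3-dipole across the C8=C8' bond of A5 on the face away from the C7' aryl group and gives the furofuranone A8 with both new C–C bonds and the second ring.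
- For: it is convergent, builds the bicycle directly, transfers the single stereocentre of A5 to the other three, and again delivers differently protected phenols (silyl and benzyl).
- Against: A5 needs its own asymmetric synthesis, and its stereocentre is benzylic, allylic and γ to the carbonyl, so it can racemise by base (dienolate) or Lewis acid (ionisation). Nothing in the substrates secures the exo orientation of the C7 aryl group in the cycloaddition. The C9 carbonyl of A8 must afterwards be reduced to CH2, typically through the lactol and an ionic reduction under Lewis-acid conditions that endanger the benzylic ring C–O bonds. The arms are untouched.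
- Comparison: it equals the chosen strategy in convergence and is stronger in end differentiation and in avoiding a diastereomer separation at the stage of 7. Its key step, however, carries more unsecured selectivity (orientation of the dipole, exo against endo) than the acyclic 1,2-induction of the chosen step, and it spends about five to seven steps on a core that the chosen route obtains in one.

Alternative 3: The core is cut at C8–C8' and at the C7'–O bond, back to the epoxy cinnamyl ether A9, in which C7 is the only stereocentre that matters. In the key step Cp2TiCl (A10, trivalent titanium) opens the terminal epoxide homolytically to a C8 radical. A 5-exo cyclisation onto the cinnamyl double bond forms C8–C8' and the first ring, and oxidative interception of the C7' benzylic radical as a halide or cation lets the C9 oxygen close the second ring, giving the differentially protected core A11.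
- For: this is the most direct of the three. The epoxide configuration is erased at the radical stage, so only C7 has to be set. The key-step product is already a (7R,8S,7'R,8'S)-syringaresinol with one benzyl and one silyl ether, on which the arms could be mounted one at a time.
- Against: enantiopure A9 needs an asymmetric route to a secondary benzylic ether carrying an acid-labile sinapyl-type cinnamyl unit. The C7' benzylic radical is as readily reduced by a second equivalent of A10 as oxidised, which stops the cascade after the first ring. The ionic closure onto a p-oxybenzylic cation need not respect the exo configuration at C7'. The titanium reagent is needed in stoichiometric amount, and the arms still have to be built as in the chosen route.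
- Comparison: on end differentiation and on avoiding a resolution this alternative is clearly stronger. The chosen strategy offers instead a core from commercial 5 in a single step and concentrates the risk in one well-understood acyclic addition rather than in a multi-event radical–polar cascade followed by the same arm chemistry.

Key step: step 8

Remark on the chemistry: 6 is formed and used as the racemate (its SMILES shows the (7R,8S,7'R,8'S) enantiomer); lignan numbering (C7–C9, C7'–C9') is used for the core and Cα/Cβ/Cγ for the glycerol arms; a reactant listed twice on a Reactants line enters the product as two molecules; the solution of 12 is not stored, so the preparation of step 7 is repeated just before step 15 and counted once.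

## Route

Step 1
Reactants: 1 L-serine [(S)-2-amino-3-hydroxypropanoic acid]
Product: 3 methyl (S)-2,3-dihydroxypropanoate, via (S)-glyceric acid 2 (not isolated)
Conditions: NaNO2, aq H2SO4, 0 °C→rt; evaporation; then MeOH, HCl (cat.), reflux
Reagents that add atoms: water (O); methanol (CO)
Why: Diazotisation of the α-amino acid gives a diazonium ion that is displaced first by the neighbouring carboxylate (α-lactone) and then by water, two inversions and hence net retention at C2; Fischer esterification of the crude acid follows.

Step 2
Reactants: 3 methyl (S)-2,3-dihydroxypropanoate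
Product: 4 methyl (S)-2-hydroxy-3-(triisopropylsilyloxy)propanoate
Conditions: TIPSCl, imidazole, CH2Cl2, 0 °C→rt
Reagents that add atoms: triisopropylsilyl chloride (CC(C)[Si](Cl)(C(C)C)C(C)C)
Why: Silylation with a bulky trialkylsilyl chloride is selective for the primary hydroxyl over the secondary one α to the ester; the stereocentre is not involved.

Step 3
Reactants: 5 sinapyl alcohol [(E)-4-(3-hydroxyprop-1-enyl)-2,6-dimethoxyphenol]; 5 sinapyl alcohol (second molecule)
Product: 6 rac-syringaresinol (cis-fused furofuran with two exo 4-hydroxy-3,5-dimethoxyphenyl groups at C7 and C7')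
Conditions: FeCl3·6H2O, acetone/H2O, rt
Reagents that add atoms: none
Why: Oxidative phenol coupling (dehydrodimerisation): one-electron oxidation of each of two molecules of 5 gives phenoxy radicals whose ortho positions are blocked by methoxy groups, so they couple at C8–C8' and both quinone methide units are captured by the C9 hydroxyls; the bicyclo[3.3.0] skeleton enforces the cis fusion and the aryl groups take the exo positions, which fixes the relative configuration of the racemate.

Step 4
Reactants: 6 rac-syringaresinol; 4 methyl (S)-2-hydroxy-3-(triisopropylsilyloxy)propanoate; 4 methyl (S)-2-hydroxy-3-(triisopropylsilyloxy)propanoate (second molecule)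
Product: 7 (7R,8S,7'R,8'S)-syringaresinol 4,4'-bis[(R)-1-(methoxycarbonyl)-2-(triisopropylsilyloxy)ethyl] ether
Conditions: PPh3, DIAD (2.5 equiv each), THF, 0 °C→rt; then chromatography (preparative HPLC on silica if needed) to remove the core diastereomer
Reagents that add atoms: none
Why: Twofold Mitsunobu etherification of a phenol with a 2-hydroxy ester: each phenoxide displaces an alkoxyphosphonium ion by SN2 with inversion, so the (S)-carbinol of 4 becomes the (R)-aryl ether at both ends; racemic 6 therefore gives 7 together with the diastereomer that carries the same (R)-arms on the (7S,8R,7'S,8'R) core, and as diastereomers the two should be separable.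

Step 5
Reactants: 7 (7R,8S,7'R,8'S)-syringaresinol 4,4'-bis[(R)-1-(methoxycarbonyl)-2-(triisopropylsilyloxy)ethyl] ether
Product: 8 (7R,8S,7'R,8'S)-syringaresinol 4,4'-bis[(R)-1-formyl-2-(triisopropylsilyloxy)ethyl] ether
Conditions: i-Bu2AlH, CH2Cl2, −78 °C; MeOH, then aq potassium sodium tartrate (KNaC4H4O6); used at once without chromatography
Reagents that add atoms: none
Why: Partial reduction of an α-alkoxy ester: the tetrahedral aluminium hemiacetal, stabilised by the α-aryloxy oxygen, persists at −78 °C until the quench, so the aldehyde is not reduced further and Cβ is untouched.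

Step 6
Reactants: 9 4-bromo-2-methoxyphenol
Product: 10 (4-bromo-2-methoxyphenoxy)(tert-butyl)dimethylsilane
Conditions: TBSCl, imidazole, CH2Cl2, rt
Reagents that add atoms: tert-butyldimethylsilyl chloride (CC(C)(C)[Si](C)(C)Cl)
Why: Imidazole-mediated silylation of a phenol; the silyl ether tolerates bromine–lithium exchange and can later be cleaved by fluoride in preference to alkyl silyl ethers.

Step 7
Reactants: 10 (4-bromo-2-methoxyphenoxy)(tert-butyl)dimethylsilane
Product: 12 [4-(tert-butyldimethylsilyloxy)-3-methoxyphenyl]titanium triisopropoxide (THF solution, used directly), via aryllithium 11 (not isolated)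
Conditions: n-BuLi, THF, −78 °C; then ClTi(O-i-Pr)3, −78→−40 °C
Reagents that add atoms: chlorotitanium triisopropoxide (CC(C)O[Ti](Cl)(OC(C)C)OC(C)C)
Why: Bromine–lithium exchange on the aryl bromide is fast at −78 °C and the lithium sits para to the silyloxy group, so no silyl migration can occur; transmetalation of 11 with ClTi(O-i-Pr)3 gives the monoaryltitanium reagent, which is less basic and less Lewis acidic than 11.

Step 8
Reactants: 8 (7R,8S,7'R,8'S)-syringaresinol 4,4'-bis[(R)-1-formyl-2-(triisopropylsilyloxy)ethyl] ether; 12 [4-(tert-butyldimethylsilyloxy)-3-methoxyphenyl]titanium triisopropoxide; 12 [4-(tert-butyldimethylsilyloxy)-3-methoxyphenyl]titanium triisopropoxide (second molecule)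
Product: 13 (7R,8S,7'R,8'S)-syringaresinol 4,4'-bis{(1S,2R)-1-[4-(tert-butyldimethylsilyloxy)-3-methoxyphenyl]-1-hydroxy-3-(triisopropylsilyloxy)prop-2-yl} ether
Conditions: 12 (excess, fresh THF solution from step 7), 8 added in THF at −78 °C, −78→−20 °C; aq NH4Cl
Reagents that add atoms: none
Why: The aryl group of 12 is transferred to each formyl carbon of 8 through an open, non-chelated transition state; polar Felkin–Anh addition of an organotitanium triisopropoxide to an α-alkoxy aldehyde is the closest known reaction type. No ring is closed: two Cα–aryl bonds and the two Cα stereocentres are formed. Each new centre is controlled by its neighbouring Cβ: the Cβ–OAr bond, the best σ* acceptor, stands perpendicular to the carbonyl plane and anti to the incoming aryl group, which travels along the Bürgi–Dunitz path over the Cβ hydrogen and not over CH2OSi, so (R)-Cβ gives (S)-Cα, the erythro (1,2-anti) unit. The step needs anti over syn selectivity at both ends and no epimerisation of Cβ. Chelation, which would give the syn unit, is suppressed because the 2,6-dimethoxyaryl ether oxygen and the triisopropylsilyl ether are poor donors and the Ti(O-i-Pr)3 centre is a weak Lewis acid, while the low basicity of 12 and the low temperature protect the labile α-aryloxy aldehyde. The two formyl groups are related by the C2 axis and lie far apart, so they react independently and the doubly anti product keeps the axis, whereas a single mis-addition gives an unsymmetrical diastereomer that should be separable. Silyl ethers, aryl ethers and the furofuran are inert to 12.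

Step 9
Reactants: 13 (7R,8S,7'R,8'S)-syringaresinol 4,4'-bis{(1S,2R)-1-[4-(tert-butyldimethylsilyloxy)-3-methoxyphenyl]-1-hydroxy-3-(triisopropylsilyloxy)prop-2-yl} ether
Product: 14 (7R,8S,7'R,8'S)-syringaresinol 4,4'-bis{(1S,2R)-1-(tert-butyldimethylsilyloxy)-1-[4-(tert-butyldimethylsilyloxy)-3-methoxyphenyl]-3-(triisopropylsilyloxy)prop-2-yl} ether
Conditions: TBSOTf, 2,6-lutidine, CH2Cl2, −78→−20 °C
Reagents that add atoms: tert-butyldimethylsilyl trifluoromethanesulfonate (CC(C)(C)[Si](C)(C)OS(=O)(=O)C(F)(F)F)
Why: Silyl triflate/2,6-lutidine silylation of hindered secondary alcohols masks the two benzylic hydroxyls, which would otherwise be activated in the Mitsunobu reaction of step 13; under buffered conditions at low temperature no benzylic centre ionises.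

Step 10
Reactants: 14 (7R,8S,7'R,8'S)-syringaresinol 4,4'-bis{(1S,2R)-1-(tert-butyldimethylsilyloxy)-1-[4-(tert-butyldimethylsilyloxy)-3-methoxyphenyl]-3-(triisopropylsilyloxy)prop-2-yl} ether
Product: 15 mono-phenol of 14 (one guaiacyl ring as 4-hydroxy-3-methoxyphenyl; the other ring and all alkyl silyl ethers unchanged)
Conditions: n-Bu4NF (1.0 equiv), THF, −78→−40 °C; AcOH quench; recovered 14 recycled
Reagents that add atoms: none
Why: Fluoride cleaves aryl silyl ethers far faster than alkyl silyl ethers because phenoxide is the better leaving group, so one equivalent at low temperature touches only phenolic O–Si bonds; the two ends are equivalent, so 15 forms statistically beside unchanged 14 and doubly desilylated material, and the latter is returned to 14 with TBSCl and imidazole.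

Step 11
Reactants: 16 D-serine [(R)-2-amino-3-hydroxypropanoic acid]
Product: 18 methyl (R)-2,3-dihydroxypropanoate, via (R)-glyceric acid 17 (not isolated)
Conditions: NaNO2, aq H2SO4, 0 °C→rt; evaporation; then MeOH, HCl (cat.), reflux
Reagents that add atoms: water (O); methanol (CO)
Why: Same diazotisation with net retention (double inversion through the α-lactone) and Fischer esterification as in step 1, in the enantiomeric series.

Step 12
Reactants: 18 methyl (R)-2,3-dihydroxypropanoate
Product: 19 methyl (R)-2-hydroxy-3-(triisopropylsilyloxy)propanoate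
Conditions: TIPSCl, imidazole, CH2Cl2, 0 °C→rt
Reagents that add atoms: triisopropylsilyl chloride (CC(C)[Si](Cl)(C(C)C)C(C)C)
Why: Selective silylation of the primary hydroxyl, as in step 2.

Step 13
Reactants: 15 mono-phenol of 14; 19 methyl (R)-2-hydroxy-3-(triisopropylsilyloxy)propanoate
Product: 20 aryl ether of 15 carrying an (S)-1-(methoxycarbonyl)-2-(triisopropylsilyloxy)ethyl group on the formerly free guaiacyl oxygen
Conditions: PPh3, DIAD, THF, 0 °C→rt
Reagents that add atoms: none
Why: Mitsunobu etherification with inversion turns the (R)-carbinol of 19 into the (S)-aryl ether; the single free phenol of 15 is the only acidic partner and the hydroxyl of 19 the only free alcohol, so no other site can react.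

Step 14
Reactants: 20 aryl ether of 15 carrying an (S)-1-(methoxycarbonyl)-2-(triisopropylsilyloxy)ethyl group
Product: 21 the corresponding (S)-aldehyde [(S)-1-formyl-2-(triisopropylsilyloxy)ethyl ether]
Conditions: i-Bu2AlH, CH2Cl2, −78 °C; MeOH, then aq potassium sodium tartrate (KNaC4H4O6); used at once
Reagents that add atoms: none
Why: Partial reduction of the α-aryloxy ester through the persistent tetrahedral aluminium hemiacetal, as in step 5; the aryl and alkyl silyl ethers are inert at −78 °C.

Step 15
Reactants: 21 (S)-aldehyde [(S)-1-formyl-2-(triisopropylsilyloxy)ethyl ether]; 12 [4-(tert-butyldimethylsilyloxy)-3-methoxyphenyl]titanium triisopropoxide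
Product: 22 hepta-silylated precursor of the target whose outer unit is (1R,2S)-1-[4-(tert-butyldimethylsilyloxy)-3-methoxyphenyl]-1-hydroxy-3-(triisopropylsilyloxy)prop-2-yl
Conditions: 12 (excess, fresh THF solution made as in step 7), 21 added in THF at −78 °C, −78→−20 °C; aq NH4Cl
Reagents that add atoms: none
Why: The same non-chelated polar Felkin–Anh addition as in step 8, now on an (S)-configured α-aryloxy aldehyde: attack anti to the Cβ–OAr bond and past the Cβ hydrogen gives (R)-Cα, the erythro (αR,βS) outer unit.

Step 16
Reactants: 22 hepta-silylated precursor of the target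
Product: 23 target CNP0316493.2
Conditions: n-Bu4NF (excess), AcOH, THF, 0 °C→rt
Reagents that add atoms: none
Why: Fluoride-mediated cleavage of all seven silyl ethers (three primary triisopropylsilyl, two secondary benzylic and two aryl tert-butyldimethylsilyl); acetic acid keeps the medium near neutral so that the p-hydroxybenzylic carbinols and the furofuran ring carbons are neither ionised nor epimerised.

## Compound list

1 | L-serine | N[C@@H](CO)C(=O)O | starting material
2 | (S)-glyceric acid | O[C@@H](CO)C(=O)O | intermediate (not isolated)
3 | methyl (S)-2,3-dihydroxypropanoate | O[C@@H](CO)C(=O)OC | intermediate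
4 | methyl (S)-2-hydroxy-3-(triisopropylsilyloxy)propanoate | O[C@@H](CO[Si](C(C)C)(C(C)C)C(C)C)C(=O)OC | intermediate
5 | sinapyl alcohol | COc1cc(/C=C/CO)cc(OC)c1O | starting material
6 | rac-syringaresinol (racemate; SMILES shows the 7R,8S,7'R,8'S enantiomer) | COc1cc([C@@H]2OC[C@@H]3[C@H]2CO[C@H]3c2cc(OC)c(O)c(OC)c2)cc(OC)c1O | intermediate
7 | (7R,8S,7'R,8'S)-syringaresinol 4,4'-bis[(R)-1-(methoxycarbonyl)-2-(triisopropylsilyloxy)ethyl] ether | COC(=O)[C@@H](CO[Si](C(C)C)(C(C)C)C(C)C)Oc1c(OC)cc([C@@H]2OC[C@@H]3[C@H]2CO[C@H]3c2cc(OC)c(O[C@H](CO[Si](C(C)C)(C(C)C)C(C)C)C(=O)OC)c(OC)c2)cc1OC | intermediate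
8 | (7R,8S,7'R,8'S)-syringaresinol 4,4'-bis[(R)-1-formyl-2-(triisopropylsilyloxy)ethyl] ether | O=C[C@@H](CO[Si](C(C)C)(C(C)C)C(C)C)Oc1c(OC)cc([C@@H]2OC[C@@H]3[C@H]2CO[C@H]3c2cc(OC)c(O[C@H](CO[Si](C(C)C)(C(C)C)C(C)C)C=O)c(OC)c2)cc1OC | intermediate
9 | 4-bromo-2-methoxyphenol | COc1cc(Br)ccc1O | starting material
10 | (4-bromo-2-methoxyphenoxy)(tert-butyl)dimethylsilane | COc1cc(Br)ccc1O[Si](C)(C)C(C)(C)C | intermediate
11 | [4-(tert-butyldimethylsilyloxy)-3-methoxyphenyl]lithium | COc1cc([Li])ccc1O[Si](C)(C)C(C)(C)C | intermediate (not isolated)
12 | [4-(tert-butyldimethylsilyloxy)-3-methoxyphenyl]titanium triisopropoxide | COc1cc([Ti](OC(C)C)(OC(C)C)OC(C)C)ccc1O[Si](C)(C)C(C)(C)C | intermediate (THF solution)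
13 | (7R,8S,7'R,8'S)-syringaresinol 4,4'-bis{(1S,2R)-1-[4-(tert-butyldimethylsilyloxy)-3-methoxyphenyl]-1-hydroxy-3-(triisopropylsilyloxy)prop-2-yl} ether | CC(C)(C)[Si](C)(C)Oc1ccc([C@H](O)[C@@H](CO[Si](C(C)C)(C(C)C)C(C)C)Oc2c(OC)cc([C@@H]3OC[C@@H]4[C@H]3CO[C@H]4c3cc(OC)c(O[C@H](CO[Si](C(C)C)(C(C)C)C(C)C)[C@@H](O)c4ccc(O[Si](C)(C)C(C)(C)C)c(OC)c4)c(OC)c3)cc2OC)cc1OC | intermediate
14 | (7R,8S,7'R,8'S)-syringaresinol 4,4'-bis{(1S,2R)-1-(tert-butyldimethylsilyloxy)-1-[4-(tert-butyldimethylsilyloxy)-3-methoxyphenyl]-3-(triisopropylsilyloxy)prop-2-yl} ether | CC(C)(C)[Si](C)(C)Oc1ccc([C@H](O[Si](C)(C)C(C)(C)C)[C@@H](CO[Si](C(C)C)(C(C)C)C(C)C)Oc2c(OC)cc([C@@H]3OC[C@@H]4[C@H]3CO[C@H]4c3cc(OC)c(O[C@H](CO[Si](C(C)C)(C(C)C)C(C)C)[C@@H](O[Si](C)(C)C(C)(C)C)c4ccc(O[Si](C)(C)C(C)(C)C)c(OC)c4)c(OC)c3)cc2OC)cc1OC | intermediate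
15 | mono-phenol of 14 (one aryl silyl ether cleaved) | Oc1ccc([C@H](O[Si](C)(C)C(C)(C)C)[C@@H](CO[Si](C(C)C)(C(C)C)C(C)C)Oc2c(OC)cc([C@@H]3OC[C@@H]4[C@H]3CO[C@H]4c3cc(OC)c(O[C@H](CO[Si](C(C)C)(C(C)C)C(C)C)[C@@H](O[Si](C)(C)C(C)(C)C)c4ccc(O[Si](C)(C)C(C)(C)C)c(OC)c4)c(OC)c3)cc2OC)cc1OC | intermediate
16 | D-serine | N[C@H](CO)C(=O)O | starting material
17 | (R)-glyceric acid | O[C@H](CO)C(=O)O | intermediate (not isolated)
18 | methyl (R)-2,3-dihydroxypropanoate | O[C@H](CO)C(=O)OC | intermediate
19 | methyl (R)-2-hydroxy-3-(triisopropylsilyloxy)propanoate | O[C@H](CO[Si](C(C)C)(C(C)C)C(C)C)C(=O)OC | intermediate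
20 | aryl ether of 15 with an (S)-1-(methoxycarbonyl)-2-(triisopropylsilyloxy)ethyl group on the guaiacyl oxygen | COC(=O)[C@H](CO[Si](C(C)C)(C(C)C)C(C)C)Oc1ccc([C@H](O[Si](C)(C)C(C)(C)C)[C@@H](CO[Si](C(C)C)(C(C)C)C(C)C)Oc2c(OC)cc([C@@H]3OC[C@@H]4[C@H]3CO[C@H]4c3cc(OC)c(O[C@H](CO[Si](C(C)C)(C(C)C)C(C)C)[C@@H](O[Si](C)(C)C(C)(C)C)c4ccc(O[Si](C)(C)C(C)(C)C)c(OC)c4)c(OC)c3)cc2OC)cc1OC | intermediate
21 | (S)-aldehyde from 20 [(S)-1-formyl-2-(triisopropylsilyloxy)ethyl ether] | O=C[C@H](CO[Si](C(C)C)(C(C)C)C(C)C)Oc1ccc([C@H](O[Si](C)(C)C(C)(C)C)[C@@H](CO[Si](C(C)C)(C(C)C)C(C)C)Oc2c(OC)cc([C@@H]3OC[C@@H]4[C@H]3CO[C@H]4c3cc(OC)c(O[C@H](CO[Si](C(C)C)(C(C)C)C(C)C)[C@@H](O[Si](C)(C)C(C)(C)C)c4ccc(O[Si](C)(C)C(C)(C)C)c(OC)c4)c(OC)c3)cc2OC)cc1OC | intermediate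
22 | hepta-silylated precursor of the target (outer unit αR,βS with free Cα–OH; three Cγ–O triisopropylsilyl ethers; two inner Cα–O and two phenolic tert-butyldimethylsilyl ethers) | COc1cc([C@@H](O)[C@H](CO[Si](C(C)C)(C(C)C)C(C)C)Oc2ccc([C@H](O[Si](C)(C)C(C)(C)C)[C@@H](CO[Si](C(C)C)(C(C)C)C(C)C)Oc3c(OC)cc([C@@H]4OC[C@@H]5[C@H]4CO[C@H]5c4cc(OC)c(O[C@H](CO[Si](C(C)C)(C(C)C)C(C)C)[C@@H](O[Si](C)(C)C(C)(C)C)c5ccc(O[Si](C)(C)C(C)(C)C)c(OC)c5)c(OC)c4)cc3OC)cc2OC)ccc1O[Si](C)(C)C(C)(C)C | intermediate
23 | CNP0316493.2 | COc1cc([C@@H](O)[C@H](CO)Oc2ccc([C@H](O)[C@@H](CO)Oc3c(OC)cc([C@@H]4OC[C@@H]5[C@H]4CO[C@H]5c4cc(OC)c(O[C@H](CO)[C@@H](O)c5ccc(O)c(OC)c5)c(OC)c4)cc3OC)cc2OC)ccc1O | target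

## Step count and least certain steps

Total: 16 steps. Longest linear sequence: 11 steps (steps 1, 2, 4, 5, 8, 9, 10, 13, 14, 15, 16, from L-serine 1). The branches from 5 (step 3), 9 (steps 6 and 7) and 16 (steps 11 and 12) are shorter.

Step 8 (key step). Most likely failure: erosion of facial selectivity at one or both formyl groups (approach syn to the Cβ–OAr bond through a chelated or loosely organised transition state), made worse by enolisation and epimerisation of the aldehyde before addition. Because two additions are needed, any shortfall per site counts twice. Fallback: setting out from 13 obtained as a mixture of Cα epimers, both carbinols are oxidised with Dess–Martin periodinane (NaHCO3, CH2Cl2) to the bis(aryl ketone) F1, in which Cβ is unchanged. F1 is then reduced under catalyst control by asymmetric transfer hydrogenation (RuCl[(R,R)-TsDPEN](p-cymene), HCO2H/Et3N). The ligand antipode is chosen by the aryl-recognition model of this catalyst class so that hydride goes to the face giving (S)-Cα. The sequence comes back to the route at 13 and replaces substrate control by reagent control.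

Step 4. Most likely failure: incomplete twofold etherification of the hindered 2,6-dimethoxyphenols and, above all, insufficient chromatographic resolution of 7 from its core diastereomer, whose differing stereocentres are separated by an aromatic ring. Fallback: setting out from 6 and 4, the racemate 6 is first resolved by preparative chromatography on a cellulose tris(3,5-dimethylphenylcarbamate) stationary phase to give (7R,8S,7'R,8'S)-syringaresinol F2. 4 is converted into the (S)-triflate F3 (Tf2O, 2,6-lutidine, CH2Cl2, −78 °C). The bis-phenoxide of F2 (Cs2CO3, MeCN, 0 °C) then displaces the triflate at both ends by SN2 with inversion. This comes back to the route at 7, with no diastereomer to remove.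

Step 5. Most likely failure: over-reduction of one or both ester groups to the primary alcohol, or epimerisation at Cβ while the aldehyde is handled. Fallback: setting out from 7, exhaustive reduction (LiBH4, THF, 0 °C) gives the bis(primary alcohol) F4, and oxidation of F4 under non-basic conditions (Dess–Martin periodinane, NaHCO3, CH2Cl2) comes back to the route at 8. Two robust steps replace one delicate one.

Step 10. Most likely failure: no discrimination between the two equivalent aryl silyl ethers beyond statistics, with laborious separation of unchanged, singly and doubly desilylated material and slow recycling. Fallback: setting out from 14, both aryl silyl ethers are cleaved deliberately (K2CO3, MeOH, rt) to give the bis-phenol F5. F5 is etherified with a deficit of 19 under the conditions of step 13 to the mono-ether F6, whose remaining phenol is silylated (TBSCl, imidazole) to come back to the route at 20. The statistical event is thereby moved from the deprotection to the coupling.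

Step 15. Most likely failure: lower facial selectivity than in step 8, because the aryloxy group on Cβ is now the less hindered guaiacyl ether, together with poor separation of the Cα epimers at this molecular size. Fallback: setting out from 22 as the epimer mixture, oxidation of the single free carbinol (Dess–Martin periodinane, NaHCO3, CH2Cl2) gives the aryl ketone F7, and transfer hydrogenation with the antipodal catalyst RuCl[(S,S)-TsDPEN](p-cymene) (HCO2H/Et3N) comes back to 22 with (R)-Cα.

## Further compounds

F1 | step 8 | bis(aryl ketone) from 13 (both Cα carbinols oxidised to C=O; Cβ R at both ends) | CC(C)(C)[Si](C)(C)Oc1ccc(C(=O)[C@@H](CO[Si](C(C)C)(C(C)C)C(C)C)Oc2c(OC)cc([C@@H]3OC[C@@H]4[C@H]3CO[C@H]4c3cc(OC)c(O[C@H](CO[Si](C(C)C)(C(C)C)C(C)C)C(=O)c4ccc(O[Si](C)(C)C(C)(C)C)c(OC)c4)c(OC)c3)cc2OC)cc1OC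
F2 | step 4 | (7R,8S,7'R,8'S)-syringaresinol (single enantiomer) | COc1cc([C@@H]2OC[C@@H]3[C@H]2CO[C@H]3c2cc(OC)c(O)c(OC)c2)cc(OC)c1O
F3 | step 4 | methyl (S)-3-(triisopropylsilyloxy)-2-(trifluoromethylsulfonyloxy)propanoate | COC(=O)[C@H](CO[Si](C(C)C)(C(C)C)C(C)C)OS(=O)(=O)C(F)(F)F
F4 | step 5 | (7R,8S,7'R,8'S)-syringaresinol 4,4'-bis[(S)-1-hydroxy-3-(triisopropylsilyloxy)prop-2-yl] ether | OC[C@@H](CO[Si](C(C)C)(C(C)C)C(C)C)Oc1c(OC)cc([C@@H]2OC[C@@H]3[C@H]2CO[C@H]3c2cc(OC)c(O[C@H](CO[Si](C(C)C)(C(C)C)C(C)C)CO)c(OC)c2)cc1OC
F5 | step 10 | bis-phenol of 14 (both aryl silyl ethers cleaved) | Oc1ccc([C@H](O[Si](C)(C)C(C)(C)C)[C@@H](CO[Si](C(C)C)(C(C)C)C(C)C)Oc2c(OC)cc([C@@H]3OC[C@@H]4[C@H]3CO[C@H]4c3cc(OC)c(O[C@H](CO[Si](C(C)C)(C(C)C)C(C)C)[C@@H](O[Si](C)(C)C(C)(C)C)c4ccc(O)c(OC)c4)c(OC)c3)cc2OC)cc1OC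
F6 | step 10 | mono-ether of the bis-phenol with an (S)-1-(methoxycarbonyl)-2-(triisopropylsilyloxy)ethyl group on one guaiacyl oxygen and the other phenol free | COC(=O)[C@H](CO[Si](C(C)C)(C(C)C)C(C)C)Oc1ccc([C@H](O[Si](C)(C)C(C)(C)C)[C@@H](CO[Si](C(C)C)(C(C)C)C(C)C)Oc2c(OC)cc([C@@H]3OC[C@@H]4[C@H]3CO[C@H]4c3cc(OC)c(O[C@H](CO[Si](C(C)C)(C(C)C)C(C)C)[C@@H](O[Si](C)(C)C(C)(C)C)c4ccc(O)c(OC)c4)c(OC)c3)cc2OC)cc1OC
F7 | step 15 | aryl ketone from 22 (outer Cα carbinol oxidised to C=O; Cβ S) | COc1cc(C(=O)[C@H](CO[Si](C(C)C)(C(C)C)C(C)C)Oc2ccc([C@H](O[Si](C)(C)C(C)(C)C)[C@@H](CO[Si](C(C)C)(C(C)C)C(C)C)Oc3c(OC)cc([C@@H]4OC[C@@H]5[C@H]4CO[C@H]5c4cc(OC)c(O[C@H](CO[Si](C(C)C)(C(C)C)C(C)C)[C@@H](O[Si](C)(C)C(C)(C)C)c5ccc(O[Si](C)(C)C(C)(C)C)c(OC)c5)c(OC)c4)cc3OC)cc2OC)ccc1O[Si](C)(C)C(C)(C)C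
A1 | alternative 1 | (5S)-5-[(1S,2R,5S)-menthyloxy]furan-2(5H)-one | O=C1O[C@H](O[C@H]2C[C@@H](C)CC[C@@H]2C(C)C)C=C1
A2 | alternative 1 | 2-(4-benzyloxy-3,5-dimethoxyphenyl)-2-lithio-1,3-dithiane | [Li]C1(SCCCS1)c1cc(OC)c(OCc2ccccc2)c(OC)c1
A3 | alternative 1 | 4-allyloxy-3,5-dimethoxybenzaldehyde | O=Cc1cc(OC)c(OCC=C)c(OC)c1
A4 | alternative 1 | trans-3,4-disubstituted 5-menthyloxybutyrolactone (new carbinol centre unassigned) | O=C1O[C@H](O[C@H]2C[C@@H](C)CC[C@@H]2C(C)C)[C@@H](C2(SCCCS2)c2cc(OC)c(OCc3ccccc3)c(OC)c2)[C@@H]1C(O)c1cc(OC)c(OCC=C)c(OC)c1
A5 | alternative 2 | (R)-5-[3,5-dimethoxy-4-(triisopropylsilyloxy)phenyl]furan-2(5H)-one | O=C1O[C@H](C=C1)c1cc(OC)c(O[Si](C(C)C)(C(C)C)C(C)C)c(OC)c1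
A6 | alternative 2 | 4-benzyloxy-3,5-dimethoxybenzaldehyde methyl (trimethylsilyl)methyl acetal (either configuration at the acetal carbon) | COC(OC[Si](C)(C)C)c1cc(OC)c(OCc2ccccc2)c(OC)c1
A7 | alternative 2 | carbonyl ylide from A6 (4-benzyloxy-3,5-dimethoxybenzylidene oxonium methylide) | [CH2-][O+]=Cc1cc(OC)c(OCc2ccccc2)c(OC)c1
A8 | alternative 2 | 9-oxo derivative (furofuranone) of the differentially protected (7R,8S,7'R,8'S)-syringaresinol | COc1cc([C@@H]2OC[C@@H]3[C@H]2C(=O)O[C@H]3c2cc(OC)c(O[Si](C(C)C)(C(C)C)C(C)C)c(OC)c2)cc(OC)c1OCc1ccccc1
A9 | alternative 3 | epoxy cinnamyl ether: 2-{(4-benzyloxy-3,5-dimethoxyphenyl)[(E)-3-(3,5-dimethoxy-4-triisopropylsilyloxyphenyl)allyloxy]methyl}oxirane (C7 as in the core; epoxide carbon as either epimer) | COc1cc([C@H](OC/C=C/c2cc(OC)c(O[Si](C(C)C)(C(C)C)C(C)C)c(OC)c2)C2CO2)cc(OC)c1OCc1ccccc1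
A10 | alternative 3 | bis(cyclopentadienyl)titanium chloride, Cp2TiCl | [Cl-].[Ti+3].c1cc[cH-]c1.c1cc[cH-]c1
A11 | alternative 3 | (7R,8S,7'R,8'S)-syringaresinol with one phenol benzylated and the other triisopropylsilylated | COc1cc([C@@H]2OC[C@@H]3[C@H]2CO[C@H]3c2cc(OC)c(O[Si](C(C)C)(C(C)C)C(C)C)c(OC)c2)cc(OC)c1OCc1ccccc1
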